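## Structural features

The target is a linear chain of eight benzene rings, A to H, joined by seven diaryl ether oxygens and carrying twenty-one free phenolic hydroxyls. It has no stereocentre, so no stereocentres stand next to each other and the problem is purely constitutional. Ring A is a 2,4,6-trihydroxyphenyl cap whose ether carbon C1 lies between two hydroxyls. Rings B, D and F are 1,4-dioxygenated with hydroxyls at C3 and C5, so the C4 oxygen is flanked by two ortho oxygens and C1 by two C–H. Rings C, E and G carry oxygen on five neighbouring carbons (ether at C1 to the preceding ring, hydroxyls at C3 to C5, ether at C6 to the following ring) with one C–H at C2; ring H is a 3,4,5-trihydroxyphenyl cap. The pairs B–C, D–E and F–G are therefore the same two-ring unit, repeated three times between the caps. The free polyphenol is readily oxidised by air, above all in base, so every hydroxyl should stay capped until the last step. The real difficulty is the ether bonds: each oxygen sits on one carbon with two ortho oxygen substituents, and the B–C, D–E and F–G ethers are ortho-substituted on the second carbon as well. The key step uses the atom pattern of ring G (and of the identical rings C and E): C3 to C6 with their four oxygens are the four carbons of a squaric ester, C1 with the ring F oxygen and C2–H are a 1-aryloxyvinyl group, and the only bond missing in the derived dienylketene is C2–C3.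

## Logic of the disconnections

**31 to 30.** The twenty-one O–H bonds are traced back to O–CH3 bonds. Methyl is the smallest cap and survives organolithiums, palladium, copper and fluoride, so every earlier intermediate is a neutral, air-stable ether. The forward step must cleave twenty-one aryl methyl ethers without touching seven diaryl ethers, and the product must be isolated without air.

**30 to 28 and 29.** The bond from C1 of ring H to the oxygen on C6 of ring G is cut so that the oxygen stays on the crowded carbon. The carbon partner 29 has no ortho substituent and is bought. The forward step is the O-arylation of a phenol flanked by an aryloxy and a methoxy group.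

**28 to 26, 26 to 24, 24 to 22, each with 21 (through 27, 25 and 23).** The C1–O bonds of rings F, D and B are cut in the same sense, and the O–Si bonds that mask the next phenol are cut with them. Because B–C, D–E and F–G are one unit, a single two-ring building block, 21, serves three times, and the octamer reduces to 21, 22 and 29. The forward steps require that 21 carries its own C6 oxygen under a group that is inert to the copper coupling and removable by fluoride, and that the coupling works with the chain phenol as the limiting partner.

**21 to 17 (through 20, 19 and 18).** The C–B bond at C1 of the first ring is traced to a C–O bond, and the sulfonate and benzyl groups are removed in turn. In the target the oxygen on C1 of rings B, D and F belongs to the crowded neighbour, so the benzyloxy oxygen of 17 serves only as a placeholder that survives the organolithium steps and is then exchanged for boron. The opposite pairing, 18 attacking a C6 carbon flanked by two oxygens, is the one avoided. Hydrogenolysis, sulfonylation and borylation must all leave the aryl silyl ether intact.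

**17 to 16.** The O–CH3 bond on C3 of the second ring is cut. Capping the phenol that the ring expansion releases means that only the C6 oxygen is unmasked later. The base must be mild enough for the silyl ether.

**16 to 13 (through 15 and 14).** The C2–C3 bond of the pentaoxygenated ring is cut. The ring falls back to a four-carbon and a two-carbon piece, and the crowded ether oxygen is already attached as a vinyl ether, so it is never made by aryl coupling. The forward step needs a thermal ring opening in which the silyloxy group turns outward, and the silyl group must survive.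

**13 to 9 and 10 (through 12 and 11).** The C–C bond between the vinyl carbon and C4 of the cyclobutenone is cut, together with the O–Si bond. This separates the squaric ester from the ring F piece. The forward step needs a 1-aryloxyvinyl anion that adds once, at low temperature.

**9 to 8, 8 to 5 (through 7 and 6), 5 to 3 and 4.** The C–Sn bond, the alkyne and the O–C(sp2) bond are cut in turn. The crowded phenol oxygen of 3 attacks a linear alkyne made in the flask from 4, so the two ortho methoxy groups do not hinder it. The demands are regiocontrol in the tin hydride addition and quick handling of the ynol ether.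

**3 to 2 to 1.** The O–benzyl bond is cut and the diol is traced to the quinone. The forward benzylation must distinguish the two hydroxyls of 2.

## Other disconnections considered

**Alternative 1:** The cut runs through ring C: the bond from the ring B oxygen to C1 and a carbon–iodine bond at C6 are removed together, leaving an aryne across C1–C6.
- Forward step: the phenoxide of the AB dimer A1 (2,6-dimethoxy-4-(2,4,6-trimethoxyphenoxy)phenol) would add to the aryne released by fluoride from the silyl triflate A2 (3,4,5-trimethoxy-2-(trimethylsilyl)phenyl triflate). The aryl anion at C6 would then take iodine from a perfluoroalkyl iodide to give the ABC iodide A3.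
- In its favour: addition to an aryne is hardly slowed by the two methoxy groups around the phenoxide oxygen and needs no metal. The C5 methoxy group next to the triple bond steers oxygen to C1 and charge to C6, and the iodine is a handle for the next ether.
- Against it here: the anion must be iodinated faster than it is protonated, and A2 takes several steps to make. Above all, the iodine in A3 lies between an aryloxy and a methoxy group, so the next C6–O bond would have to be made at a di-ortho-substituted, electron-rich aryl iodide.
- Comparison: on structure the two plans are equal, each giving the hindered ether with full regiocontrol. On mechanism the alternative is equally sound, though it depends on the relative rates of two intermolecular events where 13 to 16 is unimolecular. On step economy the alternative is better for this one bond (one step from A1 against six from 3 to 16). The chosen plan is better at the next bond, because its C6 carries oxygen and couples as the phenol, and because 21 serves three times.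

**Alternative 2:** The cut removes the bonds C2–C3 and C5–C6 of ring A (numbered from the ether carbon C1), so ring A falls apart into a malonate carrying the ring B oxygen and a three-carbon ketodiester.
- Forward step: the aryloxymalonate A4 and dimethyl 3-oxopentanedioate A5 would undergo two Claisen acylations under methoxide, the second closing the ring, to give the phloroglucinol diester A6. Its ester groups stand at C3 and C5 of ring A and its hydroxyls at C2, C4 and C6.
- In its favour: the ether oxygen between two hydroxyls is made as an alkyl aryl ether of a simple phenol and never by aryl coupling. This is the same idea as in the chosen plan and its equal, and the materials are cheaper than 10.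
- Against it here: it solves only the A-to-B ether, which the chosen plan closes in one step from commercial 22. A4 is deprotonated by methoxide to an enolate that is a poor acyl donor, so the double condensation may stall. A6 then needs ester hydrolysis, double decarboxylation and capping of three new hydroxyls, and the benzyloxy oxygen of ring B would still have to be joined to ring C between two methoxy groups.
- Comparison: on structure both create an ether at a crowded carbon by building the ring around it. On mechanism two reversible ionic acylations stand against an irreversible electrocyclic sequence, and each is well founded. On step economy the alternative is poorer, about four operations for one ether, and it gives no help with rings C, E and G.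

**Alternative 3:** The cut replaces seven C–OH bonds by C–CHO bonds, at C4 of ring A (the carbon para to the ether carbon C1) and at C3 of rings B to G.
- Forward step: the heptaaldehyde A7 would be treated with a peracid, each formyl group becoming an aryl formate by aryl migration, and methanolysis would give the heptaphenol A8.
- In its favour: in A7 every ether carbon that must accept a phenoxide lies ortho or para to a formyl group. All seven diaryl ethers could therefore be made by nucleophilic aromatic substitution of aryl fluorides, without metal and with little regard for crowding. Here the alternative is better than the chosen plan, whose four Chan–Lam couplings are its weakest bond formations. A8 also holds fourteen methyl ethers against the twenty-one of 30, so the last deprotection is lighter.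
- Against it here: seven oxidations must all go the same way in one flask on very electron-rich rings. Hydride instead of aryl migration at any one site gives an acid, the peracid may over-oxidise the rings, and formate loss in the flask exposes phenols that can be oxidised to quinones. Each fluorinated hydroxybenzaldehyde monomer also needs its own synthesis.
- Comparison: on structure the uniform ether formation is better. On mechanism both reactions are dependable singly, but the sevenfold event is exposed to statistical loss, where the chosen plan has one ring expansion on a small molecule. On step economy the alternative is equal at best, since the monomer syntheses offset the metal-free couplings.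

Key step: step 7

Remark on the chemistry: 12 and 13 hold one stereocentre (C4 of the cyclobutenone) and are racemic; step 7 destroys it, so no stereocontrol is needed. Ring positions are numbered with C1 as the ether carbon towards the preceding ring.

## Route

Step 1
Reactants: 1 2,6-dimethoxy-1,4-benzoquinone
Product: 2 2,6-dimethoxybenzene-1,4-diol
Conditions: Na2S2O4, EtOAc/H2O, rt
Reagents that add atoms: none
Why: Dithionite reduces the quinone to the hydroquinone by two-electron transfer; the two-phase mixture keeps the air-sensitive diol in the organic layer for direct use.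

Step 2
Reactants: 2 2,6-dimethoxybenzene-1,4-diol
Product: 3 4-(benzyloxy)-2,6-dimethoxyphenol
Conditions: BnBr (1.0 equiv), K2CO3 (1.0 equiv), acetone, rt, argon
Reagents that add atoms: benzyl bromide, BrCc1ccccc1
Why: Williamson ether synthesis with one equivalent each of base and halide; the C4 hydroxyl is the more acidic (two meta methoxy groups) and is unhindered, while the C1 hydroxyl is shielded and hydrogen-bonded by two ortho methoxy groups, so alkylation should occur at O-4.

Step 3
Reactants: 3 4-(benzyloxy)-2,6-dimethoxyphenol; 4 trichloroethylene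
Product: 5 5-(benzyloxy)-2-{[(E)-1,2-dichloroethenyl]oxy}-1,3-dimethoxybenzene
Conditions: K2CO3, DMF, 70 °C
Reagents that add atoms: none
Why: Base converts 4 into dichloroacetylene in the flask and the phenoxide adds to it in anti fashion (nucleophilic vinylation), which should give the E dichlorovinyl ether; a linear alkyne electrophile is not impeded by the two ortho methoxy groups.

Step 4
Reactants: 5 5-(benzyloxy)-2-{[(E)-1,2-dichloroethenyl]oxy}-1,3-dimethoxybenzene
Product: 8 5-(benzyloxy)-2-(ethynyloxy)-1,3-dimethoxybenzene, via chloroethynyl ether 6 (not isolated), via lithium acetylide 7 (not isolated)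
Conditions: n-BuLi (2.2 equiv), THF, −78 to −40 °C; MeOH, −78 °C
Reagents that add atoms: none
Why: Deprotonation and chloride loss give the chloroalkyne 6, chlorine–lithium exchange gives the acetylide 7, and cold protonation releases the terminal ynol ether; the two ortho methoxy groups should give the aryl ethynyl ether enough lifetime for immediate use.

Step 5
Reactants: 8 5-(benzyloxy)-2-(ethynyloxy)-1,3-dimethoxybenzene
Product: 9 tributyl[1-(4-benzyloxy-2,6-dimethoxyphenoxy)ethenyl]stannane
Conditions: Bu3SnH, Pd(PPh3)4 (2 mol%), THF, 0 °C to rt
Reagents that add atoms: tributyltin hydride, CCCC[SnH](CCCC)CCCC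
Why: Palladium-catalysed syn-hydrostannylation of a 1-alkoxyalkyne delivers hydride to the terminal carbon and tin to the oxygen-bearing carbon, which should give the 1-stannylvinyl ether.

Step 6
Reactants: 9 tributyl[1-(4-benzyloxy-2,6-dimethoxyphenoxy)ethenyl]stannane; 10 dimethyl squarate (3,4-dimethoxycyclobut-3-ene-1,2-dione)
Product: 13 rac-4-[1-(4-benzyloxy-2,6-dimethoxyphenoxy)ethenyl]-4-[(tert-butyldimethylsilyl)oxy]-2,3-dimethoxycyclobut-2-en-1-one, via vinyllithium 11 (not isolated), via lithium alkoxide 12 (not isolated)
Conditions: n-BuLi (1.05 equiv), THF, −78 °C; 10, −78 °C; TBSOTf, −78 to −20 °C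
Reagents that add atoms: tert-butyldimethylsilyl triflate, CC(C)(C)[Si](C)(C)OS(=O)(=O)C(F)(F)F
Why: Tin–lithium exchange gives the 1-aryloxyvinyllithium 11, held at −78 °C because of its carbenoid character; it adds once to a carbonyl of 10 (1,2-addition, the alkoxide 12 being inert to a second addition). The tertiary alkoxide is silylated in the flask and the new stereocentre forms as the racemate.

Step 7
Reactants: 13 rac-4-[1-(4-benzyloxy-2,6-dimethoxyphenoxy)ethenyl]-4-[(tert-butyldimethylsilyl)oxy]-2,3-dimethoxycyclobut-2-en-1-one
Product: 16 5-(4-benzyloxy-2,6-dimethoxyphenoxy)-4-[(tert-butyldimethylsilyl)oxy]-2,3-dimethoxyphenol, via dienylketene 14 (not isolated), via cyclohexadienone 15 (not isolated)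
Conditions: toluene (degassed), 110 °C
Reagents that add atoms: none
Why: On heating, the cyclobutenone opens by conrotatory 4π electrocyclic ring opening to the dienylketene 14, the silyloxy donor turning outward and the aryloxyvinyl group inward, so that ketene and vinyl group are cis on the central double bond. A thermal disrotatory 6π electrocyclisation then joins the ketene carbon (C3 of ring G) to the vinyl CH2 (C2) and closes the six-membered carbocycle as the cyclohexa-2,4-dienone 15, which enolises to the phenol 16. The closest known reaction type is the Moore ring expansion of 4-alkenyl-4-hydroxy- and 4-silyloxycyclobutenones from squaric esters to hydroquinone derivatives, including adducts of 1-alkoxyvinyllithiums; the aryloxy group on the vinyl carbon is a new substituent, not a new reaction. No stereocentre is formed and the one at C4 of 13 is lost. The selectivity needed is torquoselectivity and constitution: the outward turn of the oxygen donor is the electronically preferred one, and the ketene carbon can reach only the vinyl terminus, so the single C–H falls between the free hydroxyl and the ring F ether. The silyl group keeps the C6 oxygen distinct from the free C3 hydroxyl, and degassed solvent guards the electron-rich phenol against air.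

Step 8
Reactants: 16 5-(4-benzyloxy-2,6-dimethoxyphenoxy)-4-[(tert-butyldimethylsilyl)oxy]-2,3-dimethoxyphenol
Product: 17 {[6-(4-benzyloxy-2,6-dimethoxyphenoxy)-2,3,4-trimethoxyphenyl]oxy}(tert-butyl)dimethylsilane
Conditions: MeI, K2CO3, acetone, 50 °C
Reagents that add atoms: iodomethane, CI
Why: Williamson methylation of the only free phenol; the silyl ether on the hindered C6 oxygen and the benzyl ether should not react with K2CO3 in dry acetone.

Step 9
Reactants: 17 {[6-(4-benzyloxy-2,6-dimethoxyphenoxy)-2,3,4-trimethoxyphenyl]oxy}(tert-butyl)dimethylsilane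
Product: 18 4-(2-{[tert-butyl(dimethyl)silyl]oxy}-3,4,5-trimethoxyphenoxy)-3,5-dimethoxyphenol
Conditions: H2 (1 atm), Pd/C, EtOAc, rt
Reagents that add atoms: none
Why: Hydrogenolysis of the benzyl ether over palladium leaves aryl methyl ethers, the diaryl ether and the aryl silyl ether untouched.

Step 10
Reactants: 18 4-(2-{[tert-butyl(dimethyl)silyl]oxy}-3,4,5-trimethoxyphenoxy)-3,5-dimethoxyphenol
Product: 19 4-(2-{[tert-butyl(dimethyl)silyl]oxy}-3,4,5-trimethoxyphenoxy)-3,5-dimethoxyphenyl trifluoromethanesulfonate
Conditions: Tf2O, pyridine, CH2Cl2, 0 °C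
Reagents that add atoms: triflic anhydride, O=S(=O)(OS(=O)(=O)C(F)(F)F)C(F)(F)F
Why: Sulfonylation of the unhindered phenol turns the C1–O bond of the first ring into a leaving group for palladium; the silyl ether tolerates these conditions.

Step 11
Reactants: 19 4-(2-{[tert-butyl(dimethyl)silyl]oxy}-3,4,5-trimethoxyphenoxy)-3,5-dimethoxyphenyl trifluoromethanesulfonate
Product: 21 [4-(2-{[tert-butyl(dimethyl)silyl]oxy}-3,4,5-trimethoxyphenoxy)-3,5-dimethoxyphenyl]boronic acid, via pinacol boronate 20 (not isolated)
Conditions: B2pin2, PdCl2(dppf) (5 mol%), KOAc, 1,4-dioxane, 85 °C; NaIO4, NH4OAc, acetone/H2O, rt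
Reagents that add atoms: bis(pinacolato)diboron, CC1(C)OB(OC1(C)C)B1OC(C)(C)C(C)(C)O1; water, O
Why: Miyaura borylation of the aryl triflate (oxidative addition, acetate-assisted transmetalation from the diboron, reductive elimination) gives the pinacol ester 20; periodate then cleaves the pinacol to release the boronic acid, the better partner for copper-mediated arylation.

Step 12
Reactants: 21 [4-(2-{[tert-butyl(dimethyl)silyl]oxy}-3,4,5-trimethoxyphenoxy)-3,5-dimethoxyphenyl]boronic acid; 22 2,4,6-trimethoxyphenol
Product: 23 tert-butyl({6-[2,6-dimethoxy-4-(2,4,6-trimethoxyphenoxy)phenoxy]-2,3,4-trimethoxyphenyl}oxy)dimethylsilane (rings A to C)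
Conditions: Cu(OAc)2 (2 equiv), pyridine, 4 Å MS, CH2Cl2, dry air, rt; 22 in excess
Reagents that add atoms: none
Why: Chan–Lam coupling: the aryl group passes from boron to copper, the phenoxide binds, and reductive elimination from trivalent copper forms the C–O bond at room temperature; the crowded partner is the phenol and the boron-bearing carbon has no ortho substituent, the favourable pairing.

Step 13
Reactants: 23 tert-butyl({6-[2,6-dimethoxy-4-(2,4,6-trimethoxyphenoxy)phenoxy]-2,3,4-trimethoxyphenyl}oxy)dimethylsilane
Product: 24 6-[2,6-dimethoxy-4-(2,4,6-trimethoxyphenoxy)phenoxy]-2,3,4-trimethoxyphenol (ABC trimer phenol)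
Conditions: TBAF, AcOH, THF, 0 °C
Reagents that add atoms: none
Why: Fluoride cleaves the aryl silyl ether (strong Si–F bond); acetic acid buffers the phenoxide and so protects the electron-rich phenol from air oxidation, and methyl and diaryl ethers are inert.

Step 14
Reactants: 24 ABC trimer phenol; 21 [4-(2-{[tert-butyl(dimethyl)silyl]oxy}-3,4,5-trimethoxyphenoxy)-3,5-dimethoxyphenyl]boronic acid
Product: 25 ABCDE pentamer silyl ether (24 arylated on O-6 of ring C by the two-ring unit of 21; thirteen methyl ethers; silyl ether on O-6 of ring E)
Conditions: Cu(OAc)2 (2 equiv), pyridine, 4 Å MS, CH2Cl2, dry air, rt; 21 (2 equiv)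
Reagents that add atoms: none
Why: Chan–Lam coupling as in step 12; the phenol at C6 of ring C, flanked by an aryloxy and a methoxy group, is arylated by the unhindered aryl boron, and the building block is used in excess because the chain phenol is the valuable partner.

Step 15
Reactants: 25 ABCDE pentamer silyl ether
Product: 26 ABCDE pentamer phenol (free hydroxyl at C6 of ring E)
Conditions: TBAF, AcOH, THF, 0 °C
Reagents that add atoms: none
Why: Buffered fluoride desilylation as in step 13.

Step 16
Reactants: 26 ABCDE pentamer phenol; 21 [4-(2-{[tert-butyl(dimethyl)silyl]oxy}-3,4,5-trimethoxyphenoxy)-3,5-dimethoxyphenyl]boronic acid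
Product: 27 ABCDEFG heptamer silyl ether (26 arylated on O-6 of ring E by the two-ring unit of 21; eighteen methyl ethers; silyl ether on O-6 of ring G)
Conditions: Cu(OAc)2 (2 equiv), pyridine, 4 Å MS, CH2Cl2, dry air, rt; 21 (2 equiv)
Reagents that add atoms: none
Why: Chan–Lam coupling as in step 14; the local environment of the reacting phenol is the same, so the larger chain should not change the reactivity.

Step 17
Reactants: 27 ABCDEFG heptamer silyl ether
Product: 28 ABCDEFG heptamer phenol (free hydroxyl at C6 of ring G)
Conditions: TBAF, AcOH, THF, 0 °C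
Reagents that add atoms: none
Why: Buffered fluoride desilylation as in step 13.

Step 18
Reactants: 28 ABCDEFG heptamer phenol; 29 (3,4,5-trimethoxyphenyl)boronic acid
Product: 30 octamer henicosamethyl ether (28 arylated on O-6 of ring G by 3,4,5-trimethoxyphenyl; all twenty-one hydroxyls of 31 as methyl ethers)
Conditions: Cu(OAc)2 (2 equiv), pyridine, 4 Å MS, CH2Cl2, dry air, rt; 29 (3 equiv)
Reagents that add atoms: none
Why: Chan–Lam coupling of the hindered ring G phenol with a cheap, unhindered boronic acid used in excess closes the last ether.

Step 19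
Reactants: 30 octamer henicosamethyl ether
Product: 31 CNP0206369.0 (octamer with twenty-one free hydroxyls)
Conditions: BBr3 (about 3 equiv per methoxy group), CH2Cl2, −78 °C to rt; MeOH, 0 °C; work-up under argon
Reagents that add atoms: none
Why: BBr3 complexes each methoxy oxygen and bromide removes the methyl group by SN2 attack, while diaryl ethers, which have no sp3 carbon on oxygen, are inert; methanolysis of the borates releases the polyphenol.

## Compound list

1 | 2,6-dimethoxy-1,4-benzoquinone | COC1=CC(=O)C=C(OC)C1=O | starting material
2 | 2,6-dimethoxybenzene-1,4-diol | COc1cc(O)cc(OC)c1O | intermediate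
3 | 4-(benzyloxy)-2,6-dimethoxyphenol | COc1cc(OCc2ccccc2)cc(OC)c1O | intermediate
4 | trichloroethylene | ClC=C(Cl)Cl | starting material
5 | 5-(benzyloxy)-2-{[(E)-1,2-dichloroethenyl]oxy}-1,3-dimethoxybenzene | COc1cc(OCc2ccccc2)cc(OC)c1O/C(Cl)=C\Cl | intermediate
6 | 5-(benzyloxy)-2-[(chloroethynyl)oxy]-1,3-dimethoxybenzene (not isolated) | COc1cc(OCc2ccccc2)cc(OC)c1OC#CCl | intermediate
7 | lithium 2-(4-benzyloxy-2,6-dimethoxyphenoxy)ethynide (not isolated) | COc1cc(OCc2ccccc2)cc(OC)c1OC#C[Li] | intermediate
8 | 5-(benzyloxy)-2-(ethynyloxy)-1,3-dimethoxybenzene | COc1cc(OCc2ccccc2)cc(OC)c1OC#C | intermediate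
9 | tributyl[1-(4-benzyloxy-2,6-dimethoxyphenoxy)ethenyl]stannane | COc1cc(OCc2ccccc2)cc(OC)c1OC(=C)[Sn](CCCC)(CCCC)CCCC | intermediate
10 | dimethyl squarate (3,4-dimethoxycyclobut-3-ene-1,2-dione) | COC1=C(OC)C(=O)C1=O | starting material
11 | [1-(4-benzyloxy-2,6-dimethoxyphenoxy)ethenyl]lithium (not isolated) | COc1cc(OCc2ccccc2)cc(OC)c1OC(=C)[Li] | intermediate
12 | lithium alkoxide of rac-4-[1-(4-benzyloxy-2,6-dimethoxyphenoxy)ethenyl]-4-hydroxy-2,3-dimethoxycyclobut-2-en-1-one (not isolated) | COC1=C(OC)C([O-])(C(=C)Oc2c(OC)cc(OCc3ccccc3)cc2OC)C1=O.[Li+] | intermediate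
13 | rac-4-[1-(4-benzyloxy-2,6-dimethoxyphenoxy)ethenyl]-4-[(tert-butyldimethylsilyl)oxy]-2,3-dimethoxycyclobut-2-en-1-one | COC1=C(OC)C(O[Si](C)(C)C(C)(C)C)(C(=C)Oc2c(OC)cc(OCc3ccccc3)cc2OC)C1=O | intermediate
14 | (3Z)-5-(4-benzyloxy-2,6-dimethoxyphenoxy)-4-[(tert-butyldimethylsilyl)oxy]-2,3-dimethoxyhexa-1,3,5-trien-1-one (not isolated) | COC(=C=O)/C(OC)=C(/O[Si](C)(C)C(C)(C)C)C(=C)Oc1c(OC)cc(OCc2ccccc2)cc1OC | intermediate
15 | 5-(4-benzyloxy-2,6-dimethoxyphenoxy)-4-[(tert-butyldimethylsilyl)oxy]-2,3-dimethoxycyclohexa-2,4-dien-1-one (not isolated) | COC1=C(OC)C(O[Si](C)(C)C(C)(C)C)=C(Oc2c(OC)cc(OCc3ccccc3)cc2OC)CC1=O | intermediate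
16 | 5-(4-benzyloxy-2,6-dimethoxyphenoxy)-4-[(tert-butyldimethylsilyl)oxy]-2,3-dimethoxyphenol (rings F and G) | COc1c(O)cc(Oc2c(OC)cc(OCc3ccccc3)cc2OC)c(O[Si](C)(C)C(C)(C)C)c1OC | intermediate
17 | {[6-(4-benzyloxy-2,6-dimethoxyphenoxy)-2,3,4-trimethoxyphenyl]oxy}(tert-butyl)dimethylsilane | COc1cc(Oc2c(OC)cc(OCc3ccccc3)cc2OC)c(O[Si](C)(C)C(C)(C)C)c(OC)c1OC | intermediate
18 | 4-(2-{[tert-butyl(dimethyl)silyl]oxy}-3,4,5-trimethoxyphenoxy)-3,5-dimethoxyphenol | COc1cc(Oc2c(OC)cc(O)cc2OC)c(O[Si](C)(C)C(C)(C)C)c(OC)c1OC | intermediate
19 | 4-(2-{[tert-butyl(dimethyl)silyl]oxy}-3,4,5-trimethoxyphenoxy)-3,5-dimethoxyphenyl trifluoromethanesulfonate | COc1cc(Oc2c(OC)cc(OS(=O)(=O)C(F)(F)F)cc2OC)c(O[Si](C)(C)C(C)(C)C)c(OC)c1OC | intermediate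
20 | pinacol ester of 21 (not isolated) | COc1cc(Oc2c(OC)cc(B3OC(C)(C)C(C)(C)O3)cc2OC)c(O[Si](C)(C)C(C)(C)C)c(OC)c1OC | intermediate
21 | [4-(2-{[tert-butyl(dimethyl)silyl]oxy}-3,4,5-trimethoxyphenoxy)-3,5-dimethoxyphenyl]boronic acid | COc1cc(Oc2c(OC)cc(B(O)O)cc2OC)c(O[Si](C)(C)C(C)(C)C)c(OC)c1OC | intermediate
22 | 2,4,6-trimethoxyphenol | COc1cc(OC)c(O)c(OC)c1 | starting material
23 | tert-butyl({6-[2,6-dimethoxy-4-(2,4,6-trimethoxyphenoxy)phenoxy]-2,3,4-trimethoxyphenyl}oxy)dimethylsilane (rings A to C) | COc1cc(OC)c(Oc2cc(OC)c(Oc3cc(OC)c(OC)c(OC)c3O[Si](C)(C)C(C)(C)C)c(OC)c2)c(OC)c1 | intermediate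
24 | 6-[2,6-dimethoxy-4-(2,4,6-trimethoxyphenoxy)phenoxy]-2,3,4-trimethoxyphenol (ABC trimer phenol) | COc1cc(OC)c(Oc2cc(OC)c(Oc3cc(OC)c(OC)c(OC)c3O)c(OC)c2)c(OC)c1 | intermediate
25 | ABCDE pentamer, thirteen methyl ethers, tert-butyldimethylsilyl ether on O-6 of ring E | COc1cc(OC)c(Oc2cc(OC)c(Oc3cc(OC)c(OC)c(OC)c3Oc3cc(OC)c(Oc4cc(OC)c(OC)c(OC)c4O[Si](C)(C)C(C)(C)C)c(OC)c3)c(OC)c2)c(OC)c1 | intermediate
26 | ABCDE pentamer, thirteen methyl ethers, free hydroxyl at C6 of ring E | COc1cc(OC)c(Oc2cc(OC)c(Oc3cc(OC)c(OC)c(OC)c3Oc3cc(OC)c(Oc4cc(OC)c(OC)c(OC)c4O)c(OC)c3)c(OC)c2)c(OC)c1 | intermediate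
27 | ABCDEFG heptamer, eighteen methyl ethers, tert-butyldimethylsilyl ether on O-6 of ring G | COc1cc(OC)c(Oc2cc(OC)c(Oc3cc(OC)c(OC)c(OC)c3Oc3cc(OC)c(Oc4cc(OC)c(OC)c(OC)c4Oc4cc(OC)c(Oc5cc(OC)c(OC)c(OC)c5O[Si](C)(C)C(C)(C)C)c(OC)c4)c(OC)c3)c(OC)c2)c(OC)c1 | intermediate
28 | ABCDEFG heptamer, eighteen methyl ethers, free hydroxyl at C6 of ring G | COc1cc(OC)c(Oc2cc(OC)c(Oc3cc(OC)c(OC)c(OC)c3Oc3cc(OC)c(Oc4cc(OC)c(OC)c(OC)c4Oc4cc(OC)c(Oc5cc(OC)c(OC)c(OC)c5O)c(OC)c4)c(OC)c3)c(OC)c2)c(OC)c1 | intermediate
29 | (3,4,5-trimethoxyphenyl)boronic acid | COc1cc(B(O)O)cc(OC)c1OC | starting material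
30 | octamer henicosamethyl ether (all twenty-one hydroxyls of 31 as methyl ethers) | COc1cc(OC)c(Oc2cc(OC)c(Oc3cc(OC)c(OC)c(OC)c3Oc3cc(OC)c(Oc4cc(OC)c(OC)c(OC)c4Oc4cc(OC)c(Oc5cc(OC)c(OC)c(OC)c5Oc5cc(OC)c(OC)c(OC)c5)c(OC)c4)c(OC)c3)c(OC)c2)c(OC)c1 | intermediate
31 | CNP0206369.0 | Oc1cc(O)c(Oc2cc(O)c(Oc3cc(O)c(O)c(O)c3Oc3cc(O)c(Oc4cc(O)c(O)c(O)c4Oc4cc(O)c(Oc5cc(O)c(O)c(O)c5Oc5cc(O)c(O)c(O)c5)c(O)c4)c(O)c3)c(O)c2)c(O)c1 | target

## Step count and least certain steps

Total: 19 steps. Longest linear sequence: 19 steps (1 to 31); 21 re-enters in steps 14 and 16, and 4, 10, 22 and 29 are bought.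

**Step 7 (key step).** The ketene 14 may be consumed before it cyclises, by dimerisation or capture by traces of water, if crowding between the silyloxy group and the 2,6-dimethoxyaryloxy group slows the turn into the reactive conformation. The electron-rich product may also lose its silyl group and be oxidised by air at 110 °C. The fallback changes the order of events: the ring expansion is run on the smaller free carbinol, the best documented substrate class, and the two hydroquinone oxygens are told apart afterwards. It sets out from 9 and 10. Lithiation and addition as in step 6, but with an NH4Cl quench, give rac-4-[1-(4-benzyloxy-2,6-dimethoxyphenoxy)ethenyl]-4-hydroxy-2,3-dimethoxycyclobut-2-en-1-one F1. Heating in toluene gives 5-(4-benzyloxy-2,6-dimethoxyphenoxy)-2,3-dimethoxybenzene-1,4-diol F2. MeI (1 equiv) and K2CO3 in acetone should methylate the hydroxyl next to the ring C–H in preference to the one flanked by aryloxy and methoxy groups, giving 6-(4-benzyloxy-2,6-dimethoxyphenoxy)-2,3,4-trimethoxyphenol F3. TBSOTf and 2,6-lutidine then silylate the hindered hydroxyl, and the route is rejoined at 17.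

**Step 5.** Tin may be delivered to the terminal carbon, or the labile ynol ether may oligomerise on palladium; either lowers the amount of the 1-stannyl isomer. The fallback sets out from 8. Markovnikov addition of HBr (1 equiv, from TMSBr and MeOH, CH2Cl2, −78 °C) gives 5-(benzyloxy)-2-[(1-bromoethenyl)oxy]-1,3-dimethoxybenzene F4, used crude. Bromine–lithium exchange with t-BuLi (2 equiv, THF, −78 °C) gives the vinyllithium 11, where the route is rejoined within step 6.

**Step 14 (step 16 is the same reaction on a larger phenol and would be treated likewise).** Aryl transfer from copper to the di-ortho-substituted phenol may be slow, leaving time for protodeboronation and homocoupling of 21 and for oxidation of the electron-rich phenol by the copper oxidant. The fallback is a copper-catalysed Ullmann coupling without oxidant and sets out from 21. I2 and K2CO3 in MeCN replace boron by iodine to give tert-butyl{[6-(4-iodo-2,6-dimethoxyphenoxy)-2,3,4-trimethoxyphenyl]oxy}dimethylsilane F5. CuI, N,N-dimethylglycine and Cs2CO3 in 1,4-dioxane at 90 °C couple F5 with 24, and the route is rejoined at 25.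

**Step 19.** Cleavage of twenty-one ethers may stop short when partly demethylated borates precipitate, and the free polyphenol may be oxidised during isolation. The fallback is a two-stage deprotection and sets out from 30. After BBr3 treatment as in step 19, the crude polyphenol is acetylated at once (Ac2O, pyridine) to the henicosaacetate of 31 F6, which can be chromatographed, with incompletely demethylated material separated and resubmitted. HCl in MeOH under argon then removes the acetyl groups by transesterification and gives 31.

## Further compounds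

F1 | step 7 | rac-4-[1-(4-benzyloxy-2,6-dimethoxyphenoxy)ethenyl]-4-hydroxy-2,3-dimethoxycyclobut-2-en-1-one | COC1=C(OC)C(O)(C(=C)Oc2c(OC)cc(OCc3ccccc3)cc2OC)C1=O
F2 | step 7 | 5-(4-benzyloxy-2,6-dimethoxyphenoxy)-2,3-dimethoxybenzene-1,4-diol | COc1c(O)cc(Oc2c(OC)cc(OCc3ccccc3)cc2OC)c(O)c1OC
F3 | step 7 | 6-(4-benzyloxy-2,6-dimethoxyphenoxy)-2,3,4-trimethoxyphenol | COc1cc(Oc2c(OC)cc(OCc3ccccc3)cc2OC)c(O)c(OC)c1OC
F4 | step 5 | 5-(benzyloxy)-2-[(1-bromoethenyl)oxy]-1,3-dimethoxybenzene | COc1cc(OCc2ccccc2)cc(OC)c1OC(Br)=C
F5 | step 14 | tert-butyl{[6-(4-iodo-2,6-dimethoxyphenoxy)-2,3,4-trimethoxyphenyl]oxy}dimethylsilane | COc1cc(Oc2c(OC)cc(I)cc2OC)c(O[Si](C)(C)C(C)(C)C)c(OC)c1OC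
F6 | step 19 | henicosaacetate of 31 | CC(=O)Oc1cc(OC(C)=O)c(Oc2cc(OC(C)=O)c(Oc3cc(OC(C)=O)c(OC(C)=O)c(OC(C)=O)c3Oc3cc(OC(C)=O)c(Oc4cc(OC(C)=O)c(OC(C)=O)c(OC(C)=O)c4Oc4cc(OC(C)=O)c(Oc5cc(OC(C)=O)c(OC(C)=O)c(OC(C)=O)c5Oc5cc(OC(C)=O)c(OC(C)=O)c(OC(C)=O)c5)c(OC(C)=O)c4)c(OC(C)=O)c3)c(OC(C)=O)c2)c(OC(C)=O)c1
A1 | alternative 1 | 2,6-dimethoxy-4-(2,4,6-trimethoxyphenoxy)phenol (AB dimer phenol) | COc1cc(OC)c(Oc2cc(OC)c(O)c(OC)c2)c(OC)c1
A2 | alternative 1 | 3,4,5-trimethoxy-2-(trimethylsilyl)phenyl trifluoromethanesulfonate | COc1cc(OS(=O)(=O)C(F)(F)F)c([Si](C)(C)C)c(OC)c1OC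
A3 | alternative 1 | ABC trimer with iodine at C6 of ring C | COc1cc(OC)c(Oc2cc(OC)c(Oc3cc(OC)c(OC)c(OC)c3I)c(OC)c2)c(OC)c1
A4 | alternative 2 | dimethyl 2-(4-benzyloxy-3,5-dimethoxyphenoxy)propanedioate | COC(=O)C(Oc1cc(OC)c(OCc2ccccc2)c(OC)c1)C(=O)OC
A5 | alternative 2 | dimethyl 3-oxopentanedioate | COC(=O)CC(=O)CC(=O)OC
A6 | alternative 2 | dimethyl 5-(4-benzyloxy-3,5-dimethoxyphenoxy)-2,4,6-trihydroxybenzene-1,3-dicarboxylate | COC(=O)c1c(O)c(Oc2cc(OC)c(OCc3ccccc3)c(OC)c2)c(O)c(C(=O)OC)c1O
A7 | alternative 3 | octaaryl heptaaldehyde (formyl at C4 of ring A and C3 of rings B to G; fourteen methyl ethers) | O=Cc1cc(OC)c(Oc2cc(C=O)c(Oc3cc(C=O)c(OC)c(OC)c3Oc3cc(C=O)c(Oc4cc(C=O)c(OC)c(OC)c4Oc4cc(C=O)c(Oc5cc(C=O)c(OC)c(OC)c5Oc5cc(OC)c(OC)c(OC)c5)c(OC)c4)c(OC)c3)c(OC)c2)c(OC)c1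
A8 | alternative 3 | octamer heptaphenol with fourteen methyl ethers | Oc1cc(OC)c(Oc2cc(O)c(Oc3cc(O)c(OC)c(OC)c3Oc3cc(O)c(Oc4cc(O)c(OC)c(OC)c4Oc4cc(O)c(Oc5cc(O)c(OC)c(OC)c5Oc5cc(OC)c(OC)c(OC)c5)c(OC)c4)c(OC)c3)c(OC)c2)c(OC)c1
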